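**Plan**
- Retrosynthetic cuts: C13–C16 (ring D, reductive Heck of a 2-iodoenone grown from a C8 acetyl group); C8–C14 and C9–C11 (ring C, Diels–Alder); C8=C9 (lactone ring, Knoevenagel of a C20 acetoacetate onto a C9 aldehyde); C5–C10 (ring A); C1–C10 (ketone plus alkenylmetal).
- Ring A (C1–C5, C10) is not built six-membered. The unit O–C1–C10(quaternary spiro)–C20–O is the product pattern of a semipinacol shift, so C1–C5 begin as a cyclopentanol that carries at C1 a 2,2-disubstituted oxirane (C10, C20). Shift of C5 from C1 to C10 expands the ring, makes the spiro carbon and leaves O on C1 and C20.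
- Forward order: cyclopentanone (C1–C5) → ring A by one-carbon expansion → lactone ring → ring C → ring D.
- Stereochemistry: C5 from a catalytic asymmetric hydroxymethylation; C10 by relay from C5 (anti addition to the ketone, hydroxyl-directed epoxidation, stereospecific shift); C1 by hydride delivery anti to C20/C6; C8, C9, C11, C14 in the Diels–Alder step; C13 by the bridging cyclisation.

Key step: step 7

Remark: locants C1–C20 follow kaurane numbering of the target (ring A = C1–C5, C10; lactone ring = C7–C10, C20, O; ring C = C8, C9, C11–C14; ring D = C8, C13–C16); TBS = tert-butyldimethylsilyl, PMB = 4-methoxybenzyl; in step 2 the ligand enantiomer is assumed to be the one that leads to the S ketone.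

**Step 1**
Reactants: 1 3-methylcyclopent-2-en-1-one
Product: 2 [(3,3-dimethylcyclopent-1-en-1-yl)oxy]trimethylsilane
Conditions: MeMgBr, CuBr·SMe2 (5 mol%), TMSCl, HMPA, THF, −78 °C
Reagents that add atoms: methylmagnesium bromide (C[Mg]Br); chlorotrimethylsilane (C[Si](C)(C)Cl)
Why: Copper-catalysed, TMSCl-accelerated conjugate addition builds the gem-dimethyl carbon C4 and traps the enolate regiospecifically as the silyl enol ether on the C5 side (conjugate addition–enolate silylation).

**Step 2**
Reactants: 2 [(3,3-dimethylcyclopent-1-en-1-yl)oxy]trimethylsilane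
Product: 3 (S)-2-(hydroxymethyl)-3,3-dimethylcyclopentan-1-one
Conditions: aq. HCHO, Sc(OTf)3 (10 mol%), chiral 6,6'-bis(1-hydroxy-2,2-dimethylpropyl)-2,2'-bipyridine (12 mol%), DME/H2O, −20 °C
Reagents that add atoms: formaldehyde (C=O)
Why: Mukaiyama-type aldol reaction of the silicon enolate with aqueous formaldehyde under a chiral Sc(OTf)3–bipyridine Lewis acid (catalytic asymmetric hydroxymethylation) installs C6 and sets C5 by catalyst control of the enolate face, under conditions mild enough not to epimerise the new α-centre.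

**Step 3**
Reactants: 3 (S)-2-(hydroxymethyl)-3,3-dimethylcyclopentan-1-one
Product: 4 (S)-2-[(TBSO)methyl]-3,3-dimethylcyclopentan-1-one
Conditions: TBSCl, imidazole, CH2Cl2, 0 °C → rt
Reagents that add atoms: tert-butylchlorodimethylsilane (CC(C)(C)[Si](C)(C)Cl)
Why: Standard silylation of the primary alcohol removes the acidic OH before the organometallic step and blocks retro-aldol loss of formaldehyde.

**Step 4**
Reactants: 5 2,3-dibromoprop-1-ene; 6 4-methoxybenzyl alcohol
Product: 7 2-bromoallyl 4-methoxybenzyl ether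
Conditions: NaH, THF/DMF, 0 °C → rt
Reagents that add atoms: none
Why: Williamson ether synthesis in which the alkoxide displaces only the allylic bromide (SN2), the vinylic bromide being inert, giving the C9–C10–C20 unit as a vinyl bromide.

**Step 5**
Reactants: 7 2-bromoallyl 4-methoxybenzyl ether; 4 (S)-2-[(TBSO)methyl]-3,3-dimethylcyclopentan-1-one
Product: 10 (1S,2S)-2-[(TBSO)methyl]-3,3-dimethyl-1-[3-(PMBO)prop-1-en-2-yl]cyclopentan-1-ol, via alkenyllithium 8 (not isolated), via alkenylcerium dichloride 9 (not isolated)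
Conditions: 7, t-BuLi (2 equiv), Et2O, −78 °C; CeCl3, THF, −78 °C; then 4; aq. NH4Cl
Reagents that add atoms: none
Why: Bromine–lithium exchange and transmetalation to the weakly basic organocerium allow 1,2-addition to the enolisable hindered ketone, the nucleophile approaching C1 anti to the C5 substituent so that the new hydroxyl is cis to C6 (organocerium carbonyl addition).

**Step 6**
Reactants: 10 (1S,2S)-2-[(TBSO)methyl]-3,3-dimethyl-1-[3-(PMBO)prop-1-en-2-yl]cyclopentan-1-ol
Product: 11 (1S,2S)-2-[(TBSO)methyl]-3,3-dimethyl-1-[(2S)-2-(PMBO-methyl)oxiran-2-yl]cyclopentan-1-ol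
Conditions: VO(acac)2 (5 mol%), t-BuOOH, CH2Cl2, 0 °C → rt
Reagents that add atoms: tert-butyl hydroperoxide (CC(C)(C)OO)
Why: Hydroxyl-directed epoxidation of the allylic 1,1-disubstituted alkene, in which the smaller ring carbon C2 should eclipse the C9 methylene in the vanadate transition state (least A(1,2) strain) while C5 lies on the far face, so that the oxirane oxygen at C10 ends up anti to C5.

**Step 7**
Reactants: 11 (1S,2S)-2-[(TBSO)methyl]-3,3-dimethyl-1-[(2S)-2-(PMBO-methyl)oxiran-2-yl]cyclopentan-1-ol
Product: 12 (2S,3R)-3-[(TBSO)methyl]-2-(hydroxymethyl)-2-(PMBO-methyl)-4,4-dimethylcyclohexan-1-one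
Conditions: BF3·OEt2 (0.2 equiv), CH2Cl2, −78 → −40 °C
Reagents that add atoms: none
Why: BF3 coordinates the oxirane oxygen and, as the C10–O bond ionises, the ring bond C1–C5 held anti-periplanar to it shifts from C1 to C10 while the carbinol oxygen becomes the C1 carbonyl, driven by release of oxirane strain and C=O formation (semipinacol rearrangement; closest known type is the Lewis-acid 1,2-shift of tertiary 2,3-epoxy alcohols to β-hydroxy ketones with an α-quaternary carbon). Ring A (C1–C5 plus C10) is not closed by an end-on cyclisation: it arises by a suprafacial 1,2-alkyl shift that inserts C10 between C1 and C5, a one-carbon expansion of the cyclopentane. The only new stereocentre, C10, forms with inversion at the oxirane carbon, so its configuration is dictated by the epoxide of step 6, and C5 migrates with retention, which places the new C20 hydroxymethyl group cis to C6. The selectivity needed is migration of C5 and not C2: C5 is the more substituted carbon (higher migratory aptitude) and is the one anti to the oxirane C–O bond in the rotamer in which the small C2 methylene eclipses C9. Catalytic Lewis acid at low temperature should keep the shift concerted, so that no free C10 cation (flanked by two oxygenated methylenes) loses a proton or is trapped, and participation of the C6 silyl ether is excluded because it would require a trans-fused bicyclo[3.3.0] oxonium ion.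

**Step 8**
Reactants: 12 (2S,3R)-3-[(TBSO)methyl]-2-(hydroxymethyl)-2-(PMBO-methyl)-4,4-dimethylcyclohexan-1-one
Product: 13 (1S,2S,3R)-3-[(TBSO)methyl]-2-(hydroxymethyl)-2-(PMBO-methyl)-4,4-dimethylcyclohexan-1-ol
Conditions: NaBH4, MeOH, −40 → 0 °C
Reagents that add atoms: none
Why: Hydride should add to the C1 ketone from the ring face opposite the cis-disposed C20 and C6 substituents (axial attack in the chair with C6 equatorial), giving the equatorial C1 alcohol cis to C20 (substrate-controlled borohydride reduction).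

**Step 9**
Reactants: 13 (1S,2S,3R)-3-[(TBSO)methyl]-2-(hydroxymethyl)-2-(PMBO-methyl)-4,4-dimethylcyclohexan-1-ol
Product: 14 C20 acetoacetate of diol 13 (C1 hydroxyl free)
Conditions: diketene (1.05 equiv), DMAP (5 mol%), THF, −20 °C
Reagents that add atoms: diketene (C=C1CC(=O)O1)
Why: Acetoacetylation under nucleophilic catalysis is faster at the primary C20 hydroxyl than at the neopentyl secondary C1 hydroxyl and brings in C7, C8, C15 and C16 with one reagent.

**Step 10**
Reactants: 14 C20 acetoacetate of diol 13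
Product: 15 C1 acetate of 14
Conditions: Ac2O, pyridine, DMAP (cat.), CH2Cl2, 0 °C → rt
Reagents that add atoms: acetic anhydride (CC(=O)OC(C)=O)
Why: Routine DMAP-catalysed acetylation installs the C1 acetate of the target at the point where C1–OH is the only free hydroxyl.

**Step 11**
Reactants: 15 C1 acetate of 14
Product: 16 C9 primary alcohol (15 without the PMB group)
Conditions: DDQ, CH2Cl2/pH 7 buffer, 0 °C
Reagents that add atoms: none
Why: Oxidative cleavage of the 4-methoxybenzyl ether by DDQ through the benzylic oxocarbenium ion is orthogonal to the silyl ether and the esters and frees the C9 hydroxyl.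

**Step 12**
Reactants: 16 C9 primary alcohol
Product: 18 spiro alkylidene β-keto lactone (3-acetyl-5,6-dihydro-2H-pyran-2-one spiro-fused at its C5 to ring A), via aldehyde 17 (not isolated)
Conditions: Dess–Martin periodinane, NaHCO3, CH2Cl2, 0 °C → rt; then ethylenediammonium diacetate (10 mol%), 4 Å molecular sieves, rt
Reagents that add atoms: none
Why: Dess–Martin oxidation gives the non-enolisable neopentyl aldehyde, and amine-salt-catalysed intramolecular Knoevenagel condensation of the acetoacetate methylene (C8) onto it closes the six-membered lactone and creates the doubly activated C8=C9 alkene in one operation.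

**Step 13**
Reactants: 19 (1E,3E)-buta-1,3-diene-1,4-diyl diacetate
Product: 21 (1E,3E)-1,4-bis(TBSO)buta-1,3-diene, via dilithium dienediolate 20 (not isolated)
Conditions: MeLi (4 equiv), DME, −78 → 0 °C; TBSCl, HMPA, −78 °C → rt
Reagents that add atoms: tert-butylchlorodimethylsilane (CC(C)(C)[Si](C)(C)Cl)
Why: Cleavage of both enol acetates by methyllithium gives the dienediolate with retention of the E,E geometry, and O-silylation in the presence of HMPA gives the bis(silyl) dienol ether (enol acetate to silyl enol ether exchange).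

**Step 14**
Reactants: 18 spiro alkylidene β-keto lactone; 21 (1E,3E)-1,4-bis(TBSO)buta-1,3-diene
Product: 22 Diels–Alder adduct (ring C cyclohexene with C12=C13, 8-acetyl, 11,14-bis-OTBS, cis-fused to the lactone)
Conditions: 21 (3 equiv), BHT (cat.), toluene, 80 °C
Reagents that add atoms: none
Why: Normal-demand Diels–Alder reaction forms C8–C14 and C9–C11, the E,E diene giving the cis-11,14-dioxygenation, the acetyl-endo/spirolactone-exo transition state (which also keeps the C11 silyloxy group away from C10) placing both oxygens cis to C15 and H9, and the diene adding to the lactone face syn to C1 because the other face is screened by the C5 silyloxymethyl group and the C4 methyls, so that C8, C9, C11 and C14 are set together.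

**Step 15**
Reactants: 22 Diels–Alder adduct
Product: 26 vinyl ketone (C8 acryloyl group), via silyl enol ether 23 (not isolated), via Mannich base 24 (not isolated), via trimethylammonium iodide 25 (not isolated)
Conditions: TMSOTf, Et3N, CH2Cl2, 0 °C; CH2=NMe2+ I−, rt; MeI; DBU, rt
Reagents that add atoms: N,N-dimethylmethyleneiminium iodide, Eschenmoser's salt (C=[N+](C)C.[I-])
Why: Soft enolisation touches only the methyl ketone (C8 is quaternary and the esters are not enolised), the silyl enol ether undergoes a Mannich reaction with Eschenmoser's salt, and quaternisation followed by E1cB elimination gives the vinyl ketone, adding C17.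

**Step 16**
Reactants: 26 vinyl ketone
Product: 27 2-iodo vinyl ketone (iodine on C16)
Conditions: I2, pyridine, CH2Cl2, 0 °C → rt
Reagents that add atoms: iodine (II)
Why: α-Iodination of the terminal enone by pyridine conjugate addition, iodination of the enolate and elimination (Baylis–Hillman-type α-halogenation) is specific for the enone and leaves the isolated ring alkene untouched.

**Step 17**
Reactants: 27 2-iodo vinyl ketone
Product: 28 6,11,14-tris-O-TBS ether of the target
Conditions: Pd(OAc)2 (10 mol%), PPh3 (20 mol%), HCO2Na, Bu4NCl, DMF, 70 °C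
Reagents that add atoms: none
Why: Reductive Heck cyclisation in which zerovalent palladium inserts into the C16–I bond, 5-exo-trig syn-carbopalladation of C12=C13 occurs from the face that carries the acyl group (only C13 is within reach, which closes ring D as the bicyclo[3.2.1]octane and fixes C13), and formate reduces the C12–Pd bond, which cannot undergo β-hydride elimination because H11 and H13 are anti to palladium.

**Step 18**
Reactants: 28 6,11,14-tris-O-TBS ether of the target
Product: 29 target CNP0225182.1
Conditions: HF·pyridine, pyridine/THF, 0 °C → rt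
Reagents that add atoms: none
Why: Acidic fluoride removes the three silyl ethers without touching the acetate, the lactone or the enone and avoids basic conditions under which the free C14 hydroxyl could undergo retro-aldol cleavage.

**Compound list**
1 | 3-methylcyclopent-2-en-1-one | CC1=CC(=O)CC1 | starting material
2 | [(3,3-dimethylcyclopent-1-en-1-yl)oxy]trimethylsilane | C[Si](C)(C)OC1=CC(C)(C)CC1 | intermediate
3 | (S)-2-(hydroxymethyl)-3,3-dimethylcyclopentan-1-one | O=C1CCC(C)(C)[C@H]1CO | intermediate
4 | (S)-2-[(TBSO)methyl]-3,3-dimethylcyclopentan-1-one | O=C1CCC(C)(C)[C@H]1CO[Si](C)(C)C(C)(C)C | intermediate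
5 | 2,3-dibromoprop-1-ene | C=C(Br)CBr | starting material
6 | 4-methoxybenzyl alcohol | COc1ccc(CO)cc1 | starting material
7 | 2-bromoallyl 4-methoxybenzyl ether | C=C(Br)COCc1ccc(OC)cc1 | intermediate
8 | [3-(PMBO)prop-1-en-2-yl]lithium | [Li]C(=C)COCc1ccc(OC)cc1 | intermediate
9 | dichloro[3-(PMBO)prop-1-en-2-yl]cerium | Cl[Ce](Cl)C(=C)COCc1ccc(OC)cc1 | intermediate
10 | (1S,2S)-2-[(TBSO)methyl]-3,3-dimethyl-1-[3-(PMBO)prop-1-en-2-yl]cyclopentan-1-ol (OH cis to CH2OTBS) | O[C@]1(CCC(C)(C)[C@H]1CO[Si](C)(C)C(C)(C)C)C(=C)COCc1ccc(OC)cc1 | intermediate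
11 | (1S,2S)-2-[(TBSO)methyl]-3,3-dimethyl-1-[(2S)-2-(PMBO-methyl)oxiran-2-yl]cyclopentan-1-ol | O[C@]1(CCC(C)(C)[C@H]1CO[Si](C)(C)C(C)(C)C)[C@@]1(COCc2ccc(OC)cc2)CO1 | intermediate
12 | (2S,3R)-3-[(TBSO)methyl]-2-(hydroxymethyl)-2-(PMBO-methyl)-4,4-dimethylcyclohexan-1-one (CH2OH = C20, cis to C6; CH2OPMB = C9) | OC[C@]1(C(=O)CCC(C)(C)[C@H]1CO[Si](C)(C)C(C)(C)C)COCc1ccc(OC)cc1 | intermediate
13 | (1S,2S,3R)-3-[(TBSO)methyl]-2-(hydroxymethyl)-2-(PMBO-methyl)-4,4-dimethylcyclohexan-1-ol (C1 OH cis to C20) | OC[C@]1([C@@H](O)CCC(C)(C)[C@H]1CO[Si](C)(C)C(C)(C)C)COCc1ccc(OC)cc1 | intermediate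
14 | C20 acetoacetate (3-oxobutanoate) of 13, C1 hydroxyl free | CC(=O)CC(=O)OC[C@]1([C@@H](O)CCC(C)(C)[C@H]1CO[Si](C)(C)C(C)(C)C)COCc1ccc(OC)cc1 | intermediate
15 | C1 acetate of 14 | CC(=O)CC(=O)OC[C@]1([C@@H](OC(C)=O)CCC(C)(C)[C@H]1CO[Si](C)(C)C(C)(C)C)COCc1ccc(OC)cc1 | intermediate
16 | C9 primary alcohol (15 without PMB) | CC(=O)CC(=O)OC[C@]1([C@@H](OC(C)=O)CCC(C)(C)[C@H]1CO[Si](C)(C)C(C)(C)C)CO | intermediate
17 | C9 aldehyde (C20 acetoacetate, C1 acetate, C6 OTBS) | CC(=O)CC(=O)OC[C@]1([C@@H](OC(C)=O)CCC(C)(C)[C@H]1CO[Si](C)(C)C(C)(C)C)C=O | intermediate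
18 | spiro alkylidene β-keto lactone: 3-acetyl-5,6-dihydro-2H-pyran-2-one whose C5 is the spiro carbon C10 of ring A (C1 OAc, C6 OTBS) | O=C1OC[C@]2([C@@H](OC(C)=O)CCC(C)(C)[C@H]2CO[Si](C)(C)C(C)(C)C)C=C1C(C)=O | intermediate
19 | (1E,3E)-buta-1,3-diene-1,4-diyl diacetate | CC(=O)O/C=C/C=C/OC(C)=O | starting material
20 | dilithium (1E,3E)-buta-1,3-diene-1,4-diolate | [Li]O/C=C/C=C/O[Li] | intermediate
21 | (1E,3E)-1,4-bis(TBSO)buta-1,3-diene | CC(C)(C)[Si](C)(C)O/C=C/C=C/O[Si](C)(C)C(C)(C)C | intermediate
22 | Diels–Alder adduct: ring C cyclohexene (C12=C13) cis-fused to the lactone, 8-acetyl, 11,14-bis-OTBS; C1, C5, C8, C9, C10, C11, C14 configured as in the target | CC(=O)[C@@]12C(=O)OC[C@]3([C@@H](OC(C)=O)CCC(C)(C)[C@H]3CO[Si](C)(C)C(C)(C)C)[C@@H]1[C@@H](O[Si](C)(C)C(C)(C)C)C=C[C@H]2O[Si](C)(C)C(C)(C)C | intermediate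
23 | trimethylsilyl enol ether of the methyl ketone of 22 | C=C(O[Si](C)(C)C)[C@@]12C(=O)OC[C@]3([C@@H](OC(C)=O)CCC(C)(C)[C@H]3CO[Si](C)(C)C(C)(C)C)[C@@H]1[C@@H](O[Si](C)(C)C(C)(C)C)C=C[C@H]2O[Si](C)(C)C(C)(C)C | intermediate
24 | Mannich base: 3-(dimethylamino)propanoyl group on C8 | CN(C)CCC(=O)[C@@]12C(=O)OC[C@]3([C@@H](OC(C)=O)CCC(C)(C)[C@H]3CO[Si](C)(C)C(C)(C)C)[C@@H]1[C@@H](O[Si](C)(C)C(C)(C)C)C=C[C@H]2O[Si](C)(C)C(C)(C)C | intermediate
25 | trimethylammonium iodide of 24 | C[N+](C)(C)CCC(=O)[C@@]12C(=O)OC[C@]3([C@@H](OC(C)=O)CCC(C)(C)[C@H]3CO[Si](C)(C)C(C)(C)C)[C@@H]1[C@@H](O[Si](C)(C)C(C)(C)C)C=C[C@H]2O[Si](C)(C)C(C)(C)C.[I-] | intermediate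
26 | vinyl ketone: acryloyl group on C8 (C15 ketone, C16=C17) | C=CC(=O)[C@@]12C(=O)OC[C@]3([C@@H](OC(C)=O)CCC(C)(C)[C@H]3CO[Si](C)(C)C(C)(C)C)[C@@H]1[C@@H](O[Si](C)(C)C(C)(C)C)C=C[C@H]2O[Si](C)(C)C(C)(C)C | intermediate
27 | 2-iodo vinyl ketone: 2-iodoacryloyl group on C8 | C=C(I)C(=O)[C@@]12C(=O)OC[C@]3([C@@H](OC(C)=O)CCC(C)(C)[C@H]3CO[Si](C)(C)C(C)(C)C)[C@@H]1[C@@H](O[Si](C)(C)C(C)(C)C)C=C[C@H]2O[Si](C)(C)C(C)(C)C | intermediate
28 | 6,11,14-tris-O-TBS ether of the target (all stereocentres as in 29) | C=C1C(=O)[C@@]23C(=O)OC[C@]4([C@@H](OC(C)=O)CCC(C)(C)[C@H]4CO[Si](C)(C)C(C)(C)C)[C@@H]2[C@@H](O[Si](C)(C)C(C)(C)C)C[C@@H]1[C@H]3O[Si](C)(C)C(C)(C)C | intermediate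
29 | CNP0225182.1: 1-acetoxy-6,11,14-trihydroxy-15-oxo-6,7-seco-kaur-16-en-7,20-olide, (1S,5R,8R,9S,10R,11S,13S,14R) | C=C1C(=O)[C@@]23C(=O)OC[C@]4([C@@H](OC(C)=O)CCC(C)(C)[C@H]4CO)[C@@H]2[C@@H](O)C[C@@H]1[C@H]3O | target

**Totals**
Total step count: 18. Longest linear sequence: 16 steps (steps 1–3, 5–12, 14–18).

**Three steps most likely to fail**

Step 14 (Diels–Alder). The cycloaddition may be too slow, because both new bonds form at hindered carbons (C9 next to the spiro centre, C8 becoming quaternary) while each diene terminus carries a silyloxy group. Prolonged heating would then lead to desilylation and polymerisation of the diene and to conjugate-addition side reactions of the dienophile. The fallback takes the two oxygens off the diene; it sets out from 18 and returns at 22. Cycloaddition of 18 with (E)-1-acetoxybuta-1,3-diene (toluene, 80 °C), whose unsubstituted terminus bonds to C9, should give the ring C cyclohexene carrying only a C14 acetate F1. Pd(PPh3)4 and Et3N eliminate acetic acid through the allylpalladium intermediate to give the ring C 1,3-diene F2 (C11=C12–C13=C14). Addition of singlet oxygen (O2, tetraphenylporphyrin, visible light, CH2Cl2, −20 °C) to the diene face opposite the cis-fused lactone should give the 11,14-endoperoxide F3. Zn/AcOH reduces the O–O bond to the cis-11,14-diol F4, and TBSOTf/2,6-lutidine gives 22.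

Step 17 (reductive Heck). Insertion of the ring alkene may be slow, because the palladium centre must sit on C12 next to the C11 silyl ether; formate would then reduce the vinylpalladium species before ring closure, or the product enone would be over-reduced. The fallback replaces organopalladium chemistry by a free-radical chain; it sets out from 27 and returns at 28 (no new compound: F0). With (Me3Si)3SiH and AIBN in toluene at 80 °C the silyl radical abstracts iodine, the small C16 vinyl radical closes 5-exo onto C13, and the C12 radical takes hydrogen from the silane.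

Step 6 (directed epoxidation). Facial discrimination may be poor, because both carbinol substituents (C2 and C5) are ring carbons; the stereospecific shift of step 7 would then carry the wrong epoxide into the arrangement with the new hydroxymethyl group trans to C6. Because C10 carries two oxygenated methylene arms, the fallback corrects its configuration by exchanging the roles of the arms; it sets out from 10 and returns at 17. The other-face epoxide F5 rearranges under the conditions of step 7 to the hydroxy ketone with exchanged arms F6, in which the free hydroxymethyl group is the future C9 and the PMB-protected arm the future C20. NaBH4 gives the diol F7; TEMPO/PhI(OAc)2 oxidises only the primary alcohol to the hydroxy aldehyde F8; Ac2O/pyridine/DMAP gives the acetoxy aldehyde F9; DDQ frees the C20 hydroxyl to give the hydroxymethyl aldehyde F10; diketene/DMAP then gives 17, which condenses as in step 12. Both epoxide diastereomers thus converge on 18.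

**Further compounds**
F1 | step 14 | Diels–Alder adduct of 18 with (E)-1-acetoxybuta-1,3-diene: ring C cyclohex-12-ene with C14 acetate, 8-acetyl | CC(=O)[C@@]12C(=O)OC[C@]3([C@@H](OC(C)=O)CCC(C)(C)[C@H]3CO[Si](C)(C)C(C)(C)C)[C@@H]1CC=C[C@H]2OC(C)=O
F2 | step 14 | ring C 1,3-diene (C11=C12–C13=C14), 8-acetyl | CC(=O)[C@@]12C(=O)OC[C@]3([C@@H](OC(C)=O)CCC(C)(C)[C@H]3CO[Si](C)(C)C(C)(C)C)[C@@H]1C=CC=C2
F3 | step 14 | 11,14-endoperoxide (peroxide bridge cis to the acetyl group) | CC(=O)[C@@]12C(=O)OC[C@]3([C@@H](OC(C)=O)CCC(C)(C)[C@H]3CO[Si](C)(C)C(C)(C)C)[C@@H]1[C@@H]4C=C[C@H]2OO4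
F4 | step 14 | cis-11,14-diol (22 without the two ring C silyl groups) | CC(=O)[C@@]12C(=O)OC[C@]3([C@@H](OC(C)=O)CCC(C)(C)[C@H]3CO[Si](C)(C)C(C)(C)C)[C@@H]1[C@@H](O)C=C[C@H]2O
F0 | step 17 | none | none
F5 | step 6 | oxirane epimer of 11 (other alkene face) | O[C@]1(CCC(C)(C)[C@H]1CO[Si](C)(C)C(C)(C)C)[C@]1(COCc2ccc(OC)cc2)CO1
F6 | step 6 | hydroxy ketone with exchanged arms (CH2OH trans to C6 = C9; CH2OPMB cis to C6 = C20) | COc1ccc(cc1)COC[C@]1(C(=O)CCC(C)(C)[C@H]1CO[Si](C)(C)C(C)(C)C)CO
F7 | step 6 | diol from F6 (C1 OH cis to the CH2OPMB arm) | COc1ccc(cc1)COC[C@]1([C@@H](O)CCC(C)(C)[C@H]1CO[Si](C)(C)C(C)(C)C)CO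
F8 | step 6 | C9 aldehyde with free C1 hydroxyl and C20 OPMB | COc1ccc(cc1)COC[C@]1([C@@H](O)CCC(C)(C)[C@H]1CO[Si](C)(C)C(C)(C)C)C=O
F9 | step 6 | C1 acetate of F8 | COc1ccc(cc1)COC[C@]1([C@@H](OC(C)=O)CCC(C)(C)[C@H]1CO[Si](C)(C)C(C)(C)C)C=O
F10 | step 6 | C9 aldehyde with free C20 hydroxyl and C1 acetate | OC[C@]1([C@@H](OC(C)=O)CCC(C)(C)[C@H]1CO[Si](C)(C)C(C)(C)C)C=O
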